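Take each X as born with one J, a guess because J is not among the readings, and judge the flask by one number. At 8.00 h in the eta run that guess gives 3.19 M as a reading of the equilibrium quotient, the concentration of X times that of J over that of G. The zero of its scale is the even split, G and X equal with nothing gone to Q, where the quotient is the charge of G over 2, here 1.20 M. The reading stands above that, so X should end above G.

- eta: G 2.4 M; E 0.72 M; run made earlier
- flask: G 2.4 M; E 0.480 M; time 40 h

- eta (time / h: X / %, Q / %, G / %): 0.667: 12.7, 1.7, 85.0; 1.00: 19.0, 1.9, 77.3; 2.00: 34.2, 5.0, 60.5; 3.00: 44.9, 5.4, 47.9; 5.00: 57.5, 6.8, 37.8; 8.00: 60.6, 10.6, 27.6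

(each reading ± 1 percentage point)

- concentration of X at 40 h, in M
- concentration of Q at 40 h, in M
- concentration of G at 40 h, in M
- concentration of J at 40 h, in M

In the first instants X is low, 12.7% after 0.667 h in the eta run, and the first hour of that run reads 0.257 h⁻¹ as the rate of loss of G, a half-life of 2.69 h. In the middle X and J build up, the way back grows, and G flattens; because that half-life is short against 40 h, the new flask should reach the quotient early. What is about to matter then is the leak to Q, which I guess takes one E per Q at a rate proportional to G and E. The eta run, with G near 47.9% mid-run and E taken at its charge, gives a rough constant of 0.0384 M⁻¹ h⁻¹. With G in the new flask held near the last reading of the eta run, 0.662 M, E there decays with a time constant of 39.3 h, longer than the half-life of G. So by the end my reckoning has Q at 0.307 M. Putting the quotient on what remains gives X and J at 1.44 M each and G at 0.651 M.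

The forecast differs from this, with 1.53 M of X, 0.48 M of Q, 0.29 M of G and 0.1 M of J, and says “The E dependence and J are the weakest parts.”

The flask gives 1.46 M of X, 0.336 M of Q, 0.602 M of G and 1.46 M of J.

    G ⇌ X + J (K = 3.50 M, k = 0.230 h⁻¹)
    G + E → Q (k = 0.0400 M⁻¹ h⁻¹)

After 4.00 h the flask held G at 43.3%, J at 1.25 M and Q at 4.44%. From 20.0 h to 40 h the reaction of G + E to Q went on while E fell from 49.2% to 30.0% of its charge and X slipped from 63.1% to 60.9%, with the quotient ending at 3.54 M against the 3.19 M read. A neighbour flask charged with 0.60 M of G, with E and time as in the flask, has an even split at 0.300 M, below the quotient; with its 0.0761 M of Q, the quotient gives 0.458 M of X, and that flask holds 0.465 M.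

The runs were generated by integration for an exercise; noise was put on by code.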